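The constants of the steps were not on the table, so the meeting began by turning the readings into a time. The east flask is the east run continued, and the question is how long it holds intermediate A near its peak.

| flask | substrate | reagent | remark | time |
|---|---|---|---|---|
| east | 0.050 M (fed, over 12 s) | 0.10 M | the very flask that is asked about, followed so far |  |
| south-west | 0.034 M (fed, over 12 s) | 0.10 M | run made earlier |  |
| flask | 0.050 M (fed, over 12 s) | 0.100 M |  | 25 min |

- east (time / min: intermediate A / %, product / %, substrate / %): 0.200: 5.5, 0.5, 89.6; 0.667: 18.7, 0, 54.2; 1.00: 22.6, 0.7, 40.0; 1.50: 21.9, 2.4, 23.1; 2.50: 20.4, 6.3, 7.5; 3.00: 21.8, 8.3, 2.8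
- south-west (time / min: intermediate A / %, product / %, substrate / %): 1.33: 21.5, 2.9, 25.7; 3.00: 22.4, 8.4, 4.9; 6.00: 23.0, 17.4, 1.5; 10.0: 20.4, 25.4, 0.1; 12.0: 20.3, 27.7, 0.3; 20.0: 19.3, 30.0, 0.5

(standard deviation of a reading: 1 percentage point)

1. time, not beyond 25 min, at which the flask holds most intermediate A
2. the amount of intermediate A, in percent of the substrate charged, at that time
3. earliest time at which at least nineteen twentieths of that best amount are there, in min
4. latest time at which they still are, in min

- what may be going on: intermediate E -> product; intermediate A <-> intermediate B; reagent + intermediate D <-> intermediate E; substrate -> intermediate A; substrate -> intermediate C; intermediate C -> intermediate D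

The analyst reported that substrate in the east run falls from 54.2 % at 0.667 min to 7.5 % at 2.50 min, a half-life t½ of 0.642 min. She argued that the south-west readings from 10.0 min on show intermediate A with its source gone, because t½ is short against that time and substrate reads 0.1 % there. Their mean she called the floor F, 20.0 %.

The chair objected that the south-west charge was smaller. The analyst answered that at 3.00 min the east and south-west runs read 21.8 % and 22.4 % of intermediate A, against a scatter of 1 percentage point, so she carried percentages across.

The secretary added a reckoning of his own: Rf, the floor over the highest east reading of 22.6 %, comes to 0.885, and this is the floor ratio, the end amount of intermediate A as a fraction of its peak. Rf reads below the fraction 0.950 that the question sets, so he expected the east flask's window to shut inside 25 min, though Rf attaches no time to that.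

The forecaster put the peak at 22.8 % at 1.7 min, with the window from 0.92 min to 4.5 min, and called the downward crossing “poorly defined because the plateau is so flat”.

The east flask gives 22.3 % at 1.32 min, with the window from 0.850 min to 2.55 min.

    intermediate E → product (k = 0.0770 s⁻¹)
    intermediate A ⇌ intermediate B (K = 2.40, k = 0.0310 s⁻¹)
    reagent + intermediate D ⇌ intermediate E (K = 5.20 L mol⁻¹, k = 0.0360 L mol⁻¹ s⁻¹)
    substrate → intermediate A (k = 0.0120 s⁻¹)
    substrate → intermediate C (k = 0.00540 s⁻¹)
    intermediate C → intermediate D (k = 0.200 s⁻¹)

The forecast's peak height and opening stand, and the two part at the peak time, 1.32 min against 1.7 min, and at the closing, 2.55 min against 4.5 min. At 25.0 min the east flask holds 20.3 % of intermediate A, which is 0.910 of its best, beside Rf of 0.885. The neighbouring flask differs in one setting, 0.020 M of substrate. Rf times its best of 22.3 % gives 19.7 %, and at 25.0 min that neighbour holds 20.3 %.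

(The readings are simulated for an exercise; noise was put on by code.)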